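**Plan**
Numbering (eudesmane): ring A = C1–C5 + C10, ring B = C5–C10, C14 on C10, C15 on C4, side chain C11(=C13)–C12. β is the face of C14 and α the face of H5.
Cuts, in retrosynthetic order: acyl–O9; the C12 oxidation level and C11=C13; C4–C15 and C4–O; then C9–C10 (opens ring B); then C7–C11 and C12–O9 (oxa-Diels–Alder); C7=C8 (cross-metathesis); C5–C6 (alkylation).
Enabling feature: O9 and the C11 arm on C7 are 1,3-cis (both α, diaxial) on ring B, so O9–C9–C8–C7–C11–C12 can be held as one temporary oxane ring. C9 bears oxygen and can be an α-oxy radical, and a C4 ketone makes C5=C10 an acceptor at C10; this answers the dissonant 1,4-relation of O9 and O4.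
Forward: ring A is bought, the oxane helper ring is made next, and ring B closes last by cyclisation of a C9 radical onto C10. Afterwards the C4 ketone becomes the carbinol and the oxane is opened to free 9-OH and C12.
Stereochemistry: C7 comes from a catalyst-controlled cycloaddition. C9, C10 and C5 are relayed from C7 in the key step (bridge geometry, chair ring B, equilibration). C4 comes from α-face epoxidation opposite the axial C14, and C3' is bought with the acid.

Key step: step 5

Assumption: (R)-3-methylpentanoic acid 16 is taken as a catalogue compound in enantiopure form; the SMILES is read as 4α-OH, 5α-H, 7α side chain (7β-H), 9α-acyloxy, 10β-CH3, i.e. (4R,5R,7R,9R,10S,3'R).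

**Step 1**
Reactants: 1 Hagemann's ester (ethyl 2-methyl-4-oxocyclohex-2-ene-1-carboxylate, racemic); 2 allyl bromide
Product: 3 ethyl 2-methyl-4-oxo-3-(prop-2-en-1-yl)cyclohex-2-ene-1-carboxylate (racemic)
Conditions: KOtBu, tBuOH, 23 °C; then 2, 23 → 60 °C
Reagents that add atoms: none
Why: Alkylation of the extended enolate of this vinylogous β-keto ester takes place mainly at the α-carbon of the enone (future C5), the classical entry to 2-alkyl-3-methylcyclohexenones, and no lasting stereocentre is made.

**Step 2**
Reactants: 3 allylated Hagemann's ester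
Product: 5 3-methyl-2-(prop-2-en-1-yl)cyclohex-2-en-1-one, via keto acid 4 (not isolated)
Conditions: KOH, EtOH/H2O, reflux; then aq HCl, 80 °C
Reagents that add atoms: none
Why: Saponification followed by decarboxylation of the vinylogous β-keto acid removes the ester that only served to direct the alkylation and erases the sole stereocentre.

**Step 3**
Reactants: 5 3-methyl-2-(prop-2-en-1-yl)cyclohex-2-en-1-one; 6 (E)-but-2-enal (crotonaldehyde)
Product: 7 (E)-4-(2-methyl-6-oxocyclohex-1-en-1-yl)but-2-enal
Conditions: 6 (5 equiv), second-generation Hoveyda–Grubbs catalyst (3 mol %), CH2Cl2, 40 °C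
Reagents that add atoms: none
Why: Olefin cross-metathesis of a terminal alkene with an enal partner is E-selective and leaves the tetrasubstituted enone untouched.

**Step 4**
Reactants: 7 (E)-4-(2-methyl-6-oxocyclohex-1-en-1-yl)but-2-enal; 8 ethyl vinyl ether
Product: 9 2-{[(2S,4S)-2-ethoxy-3,4-dihydro-2H-pyran-4-yl]methyl}-3-methylcyclohex-2-en-1-one (2,4-cis)
Conditions: 8 (neat, excess), CrCl(L*) (5 mol %; L* = dianion of the Schiff base of 3-(1-adamantyl)-2-hydroxy-5-methylbenzaldehyde and cis-1-aminoindan-2-ol, ligand enantiomer chosen for the (2S,4S) adduct), 4 Å MS, 23 °C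
Reagents that add atoms: none
Why: In this inverse-electron-demand oxa-Diels–Alder reaction of the enal (O=C9–C8=C7) with an enol ether (C11=C12), the chiral chromium chloride complex fixes the face of C7, endo approach gives the cis acetal, and the hindered ketone enone does not act as a heterodiene.

**Step 5**
Reactants: 9 dihydropyranyl enone
Product: 11 (5R,7R,9R,10S,12S)-12-ethoxy-9α,12-epoxy-13,15-dinoreudesman-4-one (trans-fused; oxane bridge C9–O–C12–C11–C7 on the α face), via cis-fused C5 epimer 10 (not isolated)
Conditions: Fe(acac)3 (30 mol %), PhSiH3 (2.5 equiv), Na2HPO4 (buffer), EtOH, 0.01 M, 60 °C; then DBU (0.2 equiv), 23 °C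
Reagents that add atoms: none
Why: An iron hydride made from Fe(acac)3 and PhSiH3 transfers a hydrogen atom to C8 of the electron-rich enol ether, the nucleophilic α-oxy radical at C9 adds to C10 (the β-carbon of the enone), and the C5 α-keto radical is reduced and protonated by EtOH. The closest known reaction type is the iron-catalysed hydrogen-atom-transfer reductive coupling of enol ethers with enones, in effect a Giese addition of a pyranosyl-type radical. Ring B closes in the 6-endo-trig mode on C5=C10, which the enone polarity and the full substitution of C5 favour over 5-exo attack. At C9 the new bond can form only on the oxane face that carries the C6 arm (pyranosyl radicals also react axially), so O9 and C11 end 1,3-cis; at C10 ring B must form as a chair, because its boat would need an oxane chair with C6, C10 and OEt all axial, and this exposes one enone face and, since C6 and C14 are cis on C5=C10, places C14 axial and anti to O9. C5 is α to the ketone and is set by equilibration: C4 can sit only equatorial (exo) on the bridged ring B, so any cis-fused 10 drains into trans-fused 11. The step needs hydrogen atom transfer to the enol ether rather than to the enone, which the electron-poor tetrasubstituted C5=C10 secures, and it needs cyclisation to outrun radical quenching, which dilution and the lack of syn-axial partners at the planar C9 support.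

**Step 6**
Reactants: 11 tricyclic keto acetal
Product: 12 (12S)-12-ethoxy-9α,12-epoxy-13-noreudesm-4(15)-ene
Conditions: Ph3PCH3Br, KOtBu, toluene, 23 → 90 °C
Reagents that add atoms: methyltriphenylphosphonium bromide, C[P+](c1ccccc1)(c1ccccc1)c1ccccc1.[Br-]
Why: Wittig methylenation brings in C15; the base leaves the acetal intact and cannot harm C5, which already has its thermodynamic configuration.

**Step 7**
Reactants: 12 exocyclic alkene
Product: 13 (12S)-12-ethoxy-4α,15:9α,12-diepoxy-13-noreudesmane (spiro-oxirane; O on the α face of C4)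
Conditions: mCPBA, CH2Cl2, 0 °C
Reagents that add atoms: mCPBA (3-chloroperoxybenzoic acid), O=C(OO)c1cccc(Cl)c1
Why: In this Prilezhaev epoxidation the axial C14 methyl, syn-axial to C4, blocks the β face, so oxygen should arrive from the α face as is usual for 4(15)-eudesmenes.

**Step 8**
Reactants: 13 spiro-epoxide
Product: 14 (12S)-12-ethoxy-9α,12-epoxy-13-noreudesman-4α-ol
Conditions: LiEt3BH, THF, 0 → 40 °C; H2O
Reagents that add atoms: none
Why: SN2 hydride opening of the epoxide at its unsubstituted terminus C15 leaves the C4–O bond untouched, so the 4α-OH/4β-CH3 carbinol follows from step 7, and the acetal is inert to hydride.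

**Step 9**
Reactants: 14 hydroxy acetal
Product: 15 12,12-(propane-1,3-diyldisulfanediyl)-13-noreudesmane-4α,9α-diol (C7α–CH2–(1,3-dithian-2-yl); 9α-OH free)
Conditions: HS(CH2)3SH, BF3·OEt2, CH2Cl2, −40 → −10 °C
Reagents that add atoms: propane-1,3-dithiol, SCCCS
Why: Lewis-acid transthioacetalisation exchanges both C12–O bonds for C–S bonds, driven by dithiane formation, and so opens the helper ring and frees 9α-OH without touching the C9–O bond.

**Step 10**
Reactants: 15 dithianyl diol; 16 (R)-3-methylpentanoic acid
Product: 18 9-O-[(3R)-3-methylpentanoyl] derivative of 15, via mixed anhydride 17 (not isolated)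
Conditions: 16, 2,4,6-trichlorobenzoyl chloride, Et3N, toluene, 23 °C; then 15, DMAP, 23 → 60 °C
Reagents that add atoms: none
Why: Yamaguchi esterification acylates the secondary axial 9α-OH while the tertiary 4-OH stays inert, and the stereocentre of the acid is β to the carbonyl and cannot racemise.

**Step 11**
Reactants: 18 dithianyl ester
Product: 19 4α-hydroxy-9α-[(3R)-3-methylpentanoyloxy]-13-noreudesman-12-al
Conditions: MeI, CaCO3, MeCN/H2O (9:1), 45 °C
Reagents that add atoms: water, O
Why: Alkylative hydrolysis of the dithiane (S-methylation, then hydrolysis of the sulfonium ion) runs under buffered near-neutral conditions that spare the ester and the tertiary alcohol.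

**Step 12**
Reactants: 19 aldehyde
Product: 20 4α-hydroxy-9α-[(3R)-3-methylpentanoyloxy]eudesm-11(13)-en-12-al
Conditions: 37% aq HCHO, pyrrolidine (10 mol %), propionic acid (10 mol %), iPrOH, 45 °C
Reagents that add atoms: formaldehyde, C=O
Why: Amine-catalysed Mannich condensation and elimination (α-methylenation of aldehydes) installs C13 at the only enolisable position C11; with O9 already acylated no oxa-Michael addition to the new enal can occur.

**Step 13**
Reactants: 20 α-methylene aldehyde
Product: 21 target, (4R,5R,7R,9R,10S)-4-hydroxy-9-[(3R)-3-methylpentanoyloxy]eudesm-11(13)-en-12-oic acid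
Conditions: NaClO2, NaH2PO4, 2-methylbut-2-ene, tBuOH/H2O, 0 → 23 °C
Reagents that add atoms: sodium chlorite, [Na+].[O-]Cl=O
Why: Pinnick oxidation converts α,β-unsaturated aldehydes into acrylic acids without moving the double bond or touching the ester, the carbinol or any stereocentre.

**Compound list**
1 | Hagemann's ester, ethyl 2-methyl-4-oxocyclohex-2-ene-1-carboxylate (racemic) | CCOC(=O)C1CCC(=O)C=C1C | starting material
2 | allyl bromide | C=CCBr | starting material
3 | ethyl 2-methyl-4-oxo-3-(prop-2-en-1-yl)cyclohex-2-ene-1-carboxylate (racemic) | CCOC(=O)C1CCC(=O)C(CC=C)=C1C | intermediate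
4 | 2-methyl-4-oxo-3-(prop-2-en-1-yl)cyclohex-2-ene-1-carboxylic acid (not isolated) | OC(=O)C1CCC(=O)C(CC=C)=C1C | intermediate
5 | 3-methyl-2-(prop-2-en-1-yl)cyclohex-2-en-1-one | C=CCC1=C(C)CCCC1=O | intermediate
6 | (E)-but-2-enal | C/C=C/C=O | starting material
7 | (E)-4-(2-methyl-6-oxocyclohex-1-en-1-yl)but-2-enal | O=C/C=C/CC1=C(C)CCCC1=O | intermediate
8 | ethyl vinyl ether | C=COCC | starting material
9 | 2-{[(2S,4S)-2-ethoxy-3,4-dihydro-2H-pyran-4-yl]methyl}-3-methylcyclohex-2-en-1-one | CCO[C@@H]1C[C@H](CC2=C(C)CCCC2=O)C=CO1 | intermediate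
10 | cis-fused C5 epimer of 11 (5β-H; not isolated) | CCO[C@@H]3C[C@@H]1C[C@H]2[C@](C)(CCCC2=O)[C@H](O3)C1 | intermediate
11 | (5R,7R,9R,10S,12S)-12-ethoxy-9α,12-epoxy-13,15-dinoreudesman-4-one | CCO[C@@H]3C[C@@H]1C[C@@H]2[C@](C)(CCCC2=O)[C@H](O3)C1 | intermediate
12 | (12S)-12-ethoxy-9α,12-epoxy-13-noreudesm-4(15)-ene | CCO[C@@H]3C[C@@H]1C[C@@H]2[C@](C)(CCCC2=C)[C@H](O3)C1 | intermediate
13 | (12S)-12-ethoxy-4α,15:9α,12-diepoxy-13-noreudesmane | CCO[C@@H]3C[C@@H]1C[C@@H]2[C@](C)(CCC[C@@]24OC4)[C@H](O3)C1 | intermediate
14 | (12S)-12-ethoxy-9α,12-epoxy-13-noreudesman-4α-ol | CCO[C@@H]3C[C@@H]1C[C@@H]2[C@](C)(CCC[C@@]2(C)O)[C@H](O3)C1 | intermediate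
15 | 12,12-(propane-1,3-diyldisulfanediyl)-13-noreudesmane-4α,9α-diol | S1CCCSC1C[C@@H]2C[C@@H]3[C@](C)(CCC[C@@]3(C)O)[C@H](O)C2 | intermediate
16 | (R)-3-methylpentanoic acid | OC(=O)C[C@H](C)CC | starting material
17 | (R)-3-methylpentanoic 2,4,6-trichlorobenzoic anhydride (not isolated) | O=C(OC(=O)C[C@H](C)CC)c1c(Cl)cc(Cl)cc1Cl | intermediate
18 | 9-O-[(3R)-3-methylpentanoyl] derivative of 15 | S1CCCSC1C[C@@H]2C[C@@H]3[C@](C)(CCC[C@@]3(C)O)[C@H](OC(=O)C[C@H](C)CC)C2 | intermediate
19 | 4α-hydroxy-9α-[(3R)-3-methylpentanoyloxy]-13-noreudesman-12-al | O=CC[C@@H]1C[C@@H]2[C@](C)(CCC[C@@]2(C)O)[C@H](OC(=O)C[C@H](C)CC)C1 | intermediate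
20 | 4α-hydroxy-9α-[(3R)-3-methylpentanoyloxy]eudesm-11(13)-en-12-al | C=C(C=O)[C@@H]1C[C@@H]2[C@](C)(CCC[C@@]2(C)O)[C@H](OC(=O)C[C@H](C)CC)C1 | intermediate
21 | (4R,5R,7R,9R,10S)-4-hydroxy-9-[(3R)-3-methylpentanoyloxy]eudesm-11(13)-en-12-oic acid | C=C(C(=O)O)[C@@H]1C[C@@H]2[C@](C)(CCC[C@@]2(C)O)[C@H](OC(=O)C[C@H](C)CC)C1 | target

Total step count: 13. Longest linear sequence: 13 steps (from 1).

**Steps most likely to fail**

Step 5. Hydrogen atom transfer to the 1,2-disubstituted enol ether may be slow. The C9 radical may also be quenched before it reaches the hindered C10, either by reduction or by oxidation to the oxocarbenium ion and capture by ethanol. The fallback sets out from 9 and returns at 11. It makes the radical from a C9–Se bond under chain conditions in which the hydrogen donor is kept scarce. Acid-catalysed Markovnikov addition of benzeneselenol (PhSeH, cat. camphorsulfonic acid, CH2Cl2, −20 °C) to the enol ether of 9 should give the O,Se-acetal 2-{[(2S,4S)-2-ethoxy-6-(phenylselanyl)oxan-4-yl]methyl}-3-methylcyclohex-2-en-1-one F1 as a mixture of C9 epimers, both of which lead to the same radical. Slow addition of (Me3Si)3SiH and AIBN to F1 in refluxing benzene, followed by DBU, should deliver 11.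

Step 9. The Lewis acid may ionise the tertiary C4 carbinol and cause dehydration. The exchange may also stall at the bridged O,S-acetal because the ring C12–O bond opens reluctantly. The fallback sets out from 14 and returns at 19. It opens the bridge by olefination instead of thioacetalisation.
- Mild hydrolysis (AcOH/THF/H2O, 40 °C) should give the bridged lactol 9α,12-epoxy-13-noreudesmane-4α,12-diol F3.
- Excess methylidenetriphenylphosphorane should trap its open hydroxy aldehyde form as the 7α-allyl diol F4, in which C12 carries a sacrificial CH2 and 9α-OH is free.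
- Yamaguchi acylation with 16 (through 17) should give the 9-O-[(3R)-3-methylpentanoyl] allyl compound F5.
- Ozonolysis (O3, CH2Cl2, −78 °C; Me2S) removes the extra carbon and gives 19.

Step 7. Facial selectivity may erode because the α face now also carries the oxane bridge, and the acid by-product may open the spiro-epoxide. The fallback sets out from 12 and returns at 14. It replaces the polar oxygen transfer by a radical Mukaiyama hydration: Co(acac)2 (cat.), PhSiH3, O2, THF, 23 °C. The C4 radical should be trapped by the small O2 molecule away from the syn-axial C14 to give the 4α-hydroperoxide F2, which PPh3 reduces in the same flask to 14.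

**Further compounds**
F1 | step 5 | 2-{[(2S,4S)-2-ethoxy-6-(phenylselanyl)oxan-4-yl]methyl}-3-methylcyclohex-2-en-1-one (C9 epimers) | CCO[C@@H]1C[C@H](CC2=C(C)CCCC2=O)CC(O1)[Se]c1ccccc1
F2 | step 7 | (12S)-12-ethoxy-9α,12-epoxy-4α-hydroperoxy-13-noreudesmane | CCO[C@@H]3C[C@@H]1C[C@@H]2[C@](C)(CCC[C@@]2(C)OO)[C@H](O3)C1
F3 | step 9 | 9α,12-epoxy-13-noreudesmane-4α,12-diol (lactol, C12 epimers) | OC3C[C@@H]1C[C@@H]2[C@](C)(CCC[C@@]2(C)O)[C@H](O3)C1
F4 | step 9 | 7α-allyl diol, 7α-(prop-2-en-1-yl)-11,12,13-trinoreudesmane-4α,9α-diol | C=CC[C@@H]1C[C@@H]2[C@](C)(CCC[C@@]2(C)O)[C@H](O)C1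
F5 | step 9 | 9-O-[(3R)-3-methylpentanoyl] derivative of F4 | C=CC[C@@H]1C[C@@H]2[C@](C)(CCC[C@@]2(C)O)[C@H](OC(=O)C[C@H](C)CC)C1
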